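**Retrosynthetic overview**

1. The spiro-cyclohexane is opened last, at the C(spiro)–CH2 bond and the tertiary C–OH. This gives a 6-alkyl dearomatized acylphloroglucinol whose side arm is a trans-2-isopropenylcyclopentylmethyl group. Forward: oxidative 6-endo radical cyclization with O2 capture.
2. The first C(spiro)–CH2 bond comes from reductive Knoevenagel alkylation of the gem-diprenyl trione with a cyclopentane carbaldehyde.
3. The cyclopentane comes from an intramolecular aldol of the seco-p-menthane keto-aldehyde obtained from (+)-limonene 1,2-oxide, the only purchased stereocentre.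
4. The gem-diprenyl trione comes from dearomative double C-prenylation of phlorisobutyrophenone.
5. Ring order: phloroglucinol ring (bought, dearomatized first), then cyclopentane, then spiro-cyclohexane.

Assumption: commercial (+)-limonene 1,2-oxide (4R, cis/trans mixture at the epoxide, from (R)-(+)-limonene) is the chiral starting material; all enolized triones are drawn as one tautomer.

Note on the key step: I found no defensible cycloaddition, electrocyclization or sigmatropic step that closes the spiro ring of this target, so the key ring closure below is a radical cyclization.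

**Step 1**
Reactants: 1 phlorisobutyrophenone; 2 prenyl bromide
Product: 4 3,5-dihydroxy-2-(2-methylpropanoyl)-4,4-bis(3-methylbut-2-enyl)cyclohexa-2,5-dien-1-one, via 3-prenylphlorisobutyrophenone 3 (not isolated)
Conditions: 2 (2.1 equiv), NaOMe (2.1 equiv), MeOH, 0 °C → rt; aq. HCl work-up
Reagents that add atoms: none
Why: Dearomative double C-alkylation of the phloroglucinolate in a protic medium, where the second prenyl group enters at the already substituted carbon to give the gem-diprenyl vinylogous acid (separated from the 3,5-diprenyl isomer); no stereocentre is formed.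

**Step 2**
Reactants: 5 (+)-limonene 1,2-oxide
Product: 7 (3R)-6-oxo-3-(prop-1-en-2-yl)heptanal, via limonene-1,2-diol 6 (not isolated)
Conditions: H5IO6 (1.1 equiv), THF–H2O, 0 °C → rt
Reagents that add atoms: water, O
Why: Epoxide hydrolysis followed by Malaprade glycol cleavage opens the ring to the keto-aldehyde; the isopropenyl group is inert and the purchased stereocentre (C4 of limonene, C3 of 7) is untouched.

**Step 3**
Reactants: 7 (3R)-6-oxo-3-(prop-1-en-2-yl)heptanal
Product: 8 (1S,2R,5R)-2-hydroxy-2-methyl-5-(prop-1-en-2-yl)cyclopentane-1-carbaldehyde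
Conditions: pyrrolidine (20 mol %), AcOH (20 mol %), CH2Cl2, 0 °C → rt, stopped before dehydration
Reagents that add atoms: none
Why: Enamine-mediated 5-enolexo intramolecular aldol addition (aldehyde enamine onto the methyl ketone); reversible aldol and α-epimerization funnel to the most stable diastereomer, with CHO trans to the isopropenyl group and cis to the hydrogen-bonded tertiary OH, so both new centres are set by the limonene stereocentre.

**Step 4**
Reactants: 4 gem-diprenyl trione; 8 aldol aldehyde
Product: 10 3,5-dihydroxy-6-{[(1S,2R,5R)-2-hydroxy-2-methyl-5-(prop-1-en-2-yl)cyclopentyl]methyl}-2-(2-methylpropanoyl)-4,4-bis(3-methylbut-2-enyl)cyclohexa-2,5-dien-1-one, via alkylidene trione 9 (not isolated)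
Conditions: Hantzsch ester (1.3 equiv), piperidinium acetate (10 mol %), CH2Cl2, rt
Reagents that add atoms: none
Why: Knoevenagel condensation at the only free ring carbon followed by immediate conjugate transfer hydrogenation of the 2-alkylidene-1,3-dione (three-component reductive alkylation) gives C-alkylation only; no new stereocentre, and the three cyclopentane centres are carried through.

**Step 5**
Reactants: 10 6-alkyl trione
Product: 12 tomoeone A, via tertiary hydroperoxide 11 (not isolated)
Conditions: Mn(OAc)3·2H2O (20 mol %), O2 (1 atm), AcOH, rt; then PPh3, 0 °C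
Reagents that add atoms: dioxygen, O=O
Why: Mn(III)-mediated oxidative radical cyclization: the α,α-diacyl radical adds 6-endo-trig to the CH2 terminus of the isopropenyl group through a chair transition state on the trans-cyclopentane; O2 then traps the tertiary radical from the equatorial face, anti to the axial spiro carbonyl, and PPh3 reduces the hydroperoxide. The spiro centre is set in the same cyclization, with the carbonyl next to C(prenyl)2 expected equatorial, but only modest selectivity is expected.

**Compound list**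

1 | phlorisobutyrophenone, 2-methyl-1-(2,4,6-trihydroxyphenyl)propan-1-one | CC(C)C(=O)c1c(O)cc(O)cc1O | starting material
2 | prenyl bromide, 1-bromo-3-methylbut-2-ene | CC(C)=CCBr | starting material
3 | 3-prenylphlorisobutyrophenone, 2-methyl-1-[2,4,6-trihydroxy-3-(3-methylbut-2-enyl)phenyl]propan-1-one | CC(C)=CCc1c(O)cc(O)c(C(=O)C(C)C)c1O | intermediate
4 | 3,5-dihydroxy-2-(2-methylpropanoyl)-4,4-bis(3-methylbut-2-enyl)cyclohexa-2,5-dien-1-one | CC(C)=CCC1(CC=C(C)C)C(O)=CC(=O)C(C(=O)C(C)C)=C1O | intermediate
5 | (+)-limonene 1,2-oxide, (4R)-1-methyl-4-(prop-1-en-2-yl)-7-oxabicyclo[4.1.0]heptane (cis/trans mixture) | CC12CC[C@@H](C(C)=C)CC1O2 | starting material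
6 | limonene-1,2-diol, (4R)-1-methyl-4-(prop-1-en-2-yl)cyclohexane-1,2-diol | CC1(O)CC[C@@H](C(C)=C)CC1O | intermediate
7 | (3R)-6-oxo-3-(prop-1-en-2-yl)heptanal | O=CC[C@@H](CCC(C)=O)C(C)=C | intermediate
8 | (1S,2R,5R)-2-hydroxy-2-methyl-5-(prop-1-en-2-yl)cyclopentane-1-carbaldehyde | O=C[C@H]1[C@@H](CC[C@@]1(C)O)C(C)=C | intermediate
9 | 3-hydroxy-6-{[(1S,2R,5R)-2-hydroxy-2-methyl-5-(prop-1-en-2-yl)cyclopentyl]methylidene}-2-(2-methylpropanoyl)-4,4-bis(3-methylbut-2-enyl)cyclohex-2-ene-1,5-dione | CC(C)=CCC1(CC=C(C)C)C(=O)C(=C[C@H]2[C@@H](CC[C@@]2(C)O)C(C)=C)C(=O)C(C(=O)C(C)C)=C1O | intermediate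
10 | 3,5-dihydroxy-6-{[(1S,2R,5R)-2-hydroxy-2-methyl-5-(prop-1-en-2-yl)cyclopentyl]methyl}-2-(2-methylpropanoyl)-4,4-bis(3-methylbut-2-enyl)cyclohexa-2,5-dien-1-one | CC(C)=CCC1(CC=C(C)C)C(O)=C(C[C@H]2[C@@H](CC[C@@]2(C)O)C(C)=C)C(=O)C(C(=O)C(C)C)=C1O | intermediate
11 | 4′-hydroperoxide of 12 (OOH in place of the cyclohexane OH, same configuration) | CC(C)=CCC1(CC=C(C)C)C(=O)[C@@]2(C[C@H]3[C@@H](CC[C@@]3(C)O)[C@](C)(OO)C2)C(=O)C(C(=O)C(C)C)=C1O | intermediate
12 | tomoeone A, (1S,1′R,3a′R,4′R,7a′S)-1′,4,4′-trihydroxy-1′,4′-dimethyl-3-(2-methylpropanoyl)-5,5-bis(3-methylbut-2-en-1-yl)octahydrospiro[cyclohex-3-ene-1,6′-indene]-2,6-dione | CC(C)=CCC1(CC=C(C)C)C(=O)[C@@]2(C[C@H]3[C@@H](CC[C@@]3(C)O)[C@](C)(O)C2)C(=O)C(C(=O)C(C)C)=C1O | target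

**Step count**

Total: 5 steps. Longest linear sequence: 4 steps (5 → 7 → 8 → 10 → 12).

**Steps most likely to fail**

**Step 5 (radical spirocyclization).** The two chair transition states differ only in which carbonyl arm of the trione is axial, so the spiro centre may form with low selectivity and the epimer would have to be separated. Direct O2 capture at the ring carbon and cyclization onto a prenyl group may also compete. The fallback sets out from 8 and comes back at 12. Ene-type allylic chlorination of the isopropenyl group (NCS, cat. PhSeCl) gives (1S,2R,5R)-5-(3-chloroprop-1-en-2-yl)-2-hydroxy-2-methylcyclopentane-1-carbaldehyde F5. The same reductive Knoevenagel alkylation with 4 gives the allylic chloride analogue of 10 F6. K2CO3/NaI in acetone then closes the ring by polar intramolecular C-allylation of the trione anion to the 4′-methylidene spirocycle F7. A Mukaiyama hydration (Fe(acac)3, PhSiH3, O2) of the 1,1-disubstituted exocyclic alkene, which should react ahead of the trisubstituted prenyl groups, then gives 12.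

**Step 3 (aldol addition).** The ketol may dehydrate to the enal or give the wrong diastereomer. The fallback sets out from 7 and comes back at 8. The condensation is driven to completion (piperidine, AcOH, benzene, reflux) to give (5S)-2-methyl-5-(prop-1-en-2-yl)cyclopent-1-ene-1-carbaldehyde F1. Weitz–Scheffer epoxidation (H2O2, NaOH, MeOH) anti to the isopropenyl group gives (1S,2S,5R)-5-methyl-2-(prop-1-en-2-yl)-6-oxabicyclo[3.1.0]hexane-1-carbaldehyde F2. Reductive Cα–O cleavage with Na[PhSeB(OEt)3] in EtOH/AcOH, then α-epimerization to the trans aldehyde, gives 8.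

**Step 4 (reductive alkylation).** The β-hydroxy aldehyde may undergo retro-aldol or dehydration under amine catalysis before it is trapped. The fallback sets out from 8 and comes back at 10. The tertiary alcohol is masked (TMS-imidazole) as (1S,2R,5R)-2-methyl-5-(prop-1-en-2-yl)-2-(trimethylsilyloxy)cyclopentane-1-carbaldehyde F3, which blocks the retro-aldol. Reductive alkylation with 4 gives the trimethylsilyl ether of 10 F4. Mild desilylation (citric acid, MeOH) gives 10.

**Further compounds**

F1 | step 3 | (5S)-2-methyl-5-(prop-1-en-2-yl)cyclopent-1-ene-1-carbaldehyde | O=CC1=C(C)CC[C@H]1C(C)=C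
F2 | step 3 | (1S,2S,5R)-5-methyl-2-(prop-1-en-2-yl)-6-oxabicyclo[3.1.0]hexane-1-carbaldehyde | O=C[C@]12[C@@H](CC[C@@]1(C)O2)C(C)=C
F3 | step 4 | (1S,2R,5R)-2-methyl-5-(prop-1-en-2-yl)-2-(trimethylsilyloxy)cyclopentane-1-carbaldehyde | O=C[C@H]1[C@@H](CC[C@@]1(C)O[Si](C)(C)C)C(C)=C
F4 | step 4 | trimethylsilyl ether of 10 at the cyclopentane carbinol | CC(C)=CCC1(CC=C(C)C)C(O)=C(C[C@H]2[C@@H](CC[C@@]2(C)O[Si](C)(C)C)C(C)=C)C(=O)C(C(=O)C(C)C)=C1O
F5 | step 5 | (1S,2R,5R)-5-(3-chloroprop-1-en-2-yl)-2-hydroxy-2-methylcyclopentane-1-carbaldehyde | O=C[C@H]1[C@@H](CC[C@@]1(C)O)C(=C)CCl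
F6 | step 5 | analogue of 10 with a 3-chloroprop-1-en-2-yl group in place of the isopropenyl group | CC(C)=CCC1(CC=C(C)C)C(O)=C(C[C@H]2[C@@H](CC[C@@]2(C)O)C(=C)CCl)C(=O)C(C(=O)C(C)C)=C1O
F7 | step 5 | (1S,1′R,3a′R,7a′S)-1′,4-dihydroxy-1′-methyl-4′-methylidene-3-(2-methylpropanoyl)-5,5-bis(3-methylbut-2-en-1-yl)octahydrospiro[cyclohex-3-ene-1,6′-indene]-2,6-dione | CC(C)=CCC1(CC=C(C)C)C(=O)[C@@]2(C[C@H]3[C@@H](CC[C@@]3(C)O)C(=C)C2)C(=O)C(C(=O)C(C)C)=C1O
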